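**Plan**

- Retrosynthesis: the silyl ether is removed last; the side chain is cut at C5′–C6′ (the allylic CH2 and the CH2 on the cyclohexene) into a chromene allylic bromide and an α-cyclogeranyl sulfone.
- The pyran ring is then opened at C3=C4, the cis alkene lying between arene carbon C4a and the fully substituted C2 that already carries O1. This leaves a 2-vinylphenyl ether of a tertiary vinyl carbinol. Its O1–C2 bond is cut to a 2-vinylphenol and geranyl methyl carbonate.
- Forward, chromene half: the arene is bought, O1–C2 is made first, the pyran ring is closed second by metathesis, and the prenyl terminus is then oxidised at its E-methyl and brominated.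
- Forward, cyclohexene half: the ring is closed by cation–olefin cyclisation of geranic acid and the acid is taken on to the sulfone. The halves are joined by sulfone alkylation, followed by desulfonylation and desilylation.
- Stereochemistry: C2 (S) comes from the chiral ligand in the palladium-catalysed allylic etherification. Cyclohexene C1 (S) comes from resolution of α-cyclogeranic acid. The E alkene comes from the E-selective SeO2 oxidation.

Key step: step 5

Assumption: the ligand in step 4 and 1-phenylethylamine in step 9 are used as the antipodes that favour the (S)-configured products; both chiral agents are sold as either antipode.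

**Route**

Step 1
Reactants: 1 2,5-dihydroxybenzaldehyde
Product: 2 2-hydroxy-5-(triisopropylsilyloxy)benzaldehyde
Conditions: TIPSCl (1.05 equiv), imidazole, DMF, 0 °C to rt
Reagents that add atoms: triisopropylsilyl chloride CC(C)[Si](Cl)(C(C)C)C(C)C
Why: Selective O-silylation; the 2-hydroxyl is held in a hydrogen bond to the formyl group and flanked by it, so the free 5-hydroxyl should be silylated first.

Step 2
Reactants: 2 2-hydroxy-5-(triisopropylsilyloxy)benzaldehyde
Product: 3 2-ethenyl-4-(triisopropylsilyloxy)phenol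
Conditions: Ph3PCH3Br (2.4 equiv), KOtBu (2.3 equiv), THF, 0 °C; then 2, 0 °C to rt
Reagents that add atoms: methyltriphenylphosphonium bromide C[P+](c1ccccc1)(c1ccccc1)c1ccccc1.[Br-]
Why: Wittig methylenation; one equivalent of ylide is spent on the phenol and the second converts the aldehyde of the phenoxide into the styrene, a standard way to 2-vinylphenols.

Step 3
Reactants: 4 geraniol
Product: 5 geranyl methyl carbonate [(E)-3,7-dimethylocta-2,6-dien-1-yl methyl carbonate]
Conditions: ClCO2Me, pyridine, CH2Cl2, 0 °C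
Reagents that add atoms: methyl chloroformate COC(=O)Cl
Why: Acylation of the primary allylic alcohol with a chloroformate under base, which leaves the E alkene in place.

Step 4
Reactants: 3 2-ethenyl-4-(triisopropylsilyloxy)phenol; 5 geranyl methyl carbonate
Product: 6 triisopropyl{4-{[(S)-3,7-dimethylocta-1,6-dien-3-yl]oxy}-3-ethenylphenoxy}silane
Conditions: Pd2(dba)3·CHCl3 (2 mol %), trans-N,N′-(cyclohexane-1,2-diyl)bis[2-(diphenylphosphino)benzamide] (6 mol %, the antipode that furnishes (S)-6), CH2Cl2, rt
Reagents that add atoms: none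
Why: Tsuji–Trost asymmetric allylic etherification; zerovalent palladium ionises the carbonate to a π-allyl complex with loss of CO2 and methoxide, the methoxide deprotonates the phenol, and the phenoxide attacks the more substituted allyl terminus inside the chiral pocket of the ligand, which is expected to set the (S) tertiary ether centre (the later C2).

Step 5
Reactants: 6 triisopropyl{4-{[(S)-3,7-dimethylocta-1,6-dien-3-yl]oxy}-3-ethenylphenoxy}silane
Product: 7 (S)-2-methyl-2-(4-methylpent-3-en-1-yl)-6-(triisopropylsilyloxy)-2H-chromene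
Conditions: RuCl2(PCy3)2(=CHPh) (first-generation Grubbs catalyst, 5 mol %), CH2Cl2 (0.01 M), 40 °C
Reagents that add atoms: none
Why: Ring-closing olefin metathesis: the ruthenium benzylidene loses PCy3 and exchanges onto the unhindered styrenyl vinyl group, the new aryl-substituted carbene adds in a [2+2] sense to the vinyl group on the carbinol carbon, and the ruthenacyclobutane cycloreverts to the C3=C4 alkene and Ru=CH2, which carries the chain and sheds ethylene. The closest known reaction is the ring-closing metathesis of 2-vinylphenyl allyl ethers to 2H-chromenes, which tolerates a fully substituted C2. The pyran ring closes as a six-membered ring by joining the two terminal alkene carbons that become C3 and C4, and the ring size forces the new alkene cis. No stereocentre is created, and the C2 configuration from step 4 is kept because no bond to C2 is made or broken. The step needs chemoselectivity for the two monosubstituted alkenes over the vinyl/trisubstituted pair, which would give a cyclopentene and isobutene; initiation at the styrene, the absence of a free allylic hydroxyl and the low reactivity of this catalyst toward trisubstituted alkenes should secure it, and dilution should suppress cross-metathesis.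

Step 6
Reactants: 7 (S)-2-methyl-2-(4-methylpent-3-en-1-yl)-6-(triisopropylsilyloxy)-2H-chromene
Product: 8 (E)-2-methyl-5-[(S)-2-methyl-6-(triisopropylsilyloxy)-2H-chromen-2-yl]pent-2-en-1-ol
Conditions: SeO2 (0.5 equiv), t-BuOOH (3 equiv), CH2Cl2, 0 °C to rt
Reagents that add atoms: tert-butyl hydroperoxide CC(C)(C)OO (oxygen source, relayed by selenium dioxide O=[Se]=O)
Why: Allylic oxidation by SeO2 (ene reaction, then [2,3]-sigmatropic shift), which on a gem-dimethyl trisubstituted alkene hydroxylates the E-methyl; the chromene alkene has no allylic hydrogen and should be left alone.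

Step 7
Reactants: 8 (E)-2-methyl-5-[(S)-2-methyl-6-(triisopropylsilyloxy)-2H-chromen-2-yl]pent-2-en-1-ol
Product: 9 (S)-2-[(E)-5-bromo-4-methylpent-3-en-1-yl]-2-methyl-6-(triisopropylsilyloxy)-2H-chromene
Conditions: CBr4, PPh3, CH2Cl2, 0 °C
Reagents that add atoms: carbon tetrabromide BrC(Br)(Br)Br
Why: Appel bromination under near-neutral conditions, which converts primary allylic alcohols into the bromides without allylic shift or loss of alkene geometry and spares the acid-sensitive chromene.

Step 8
Reactants: 10 geranic acid (the commercial E/Z mixture serves equally)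
Product: 11 (±)-α-cyclogeranic acid [(±)-2,6,6-trimethylcyclohex-2-ene-1-carboxylic acid]
Conditions: 85% H3PO4, 90 °C
Reagents that add atoms: none
Why: Acid-promoted cation–olefin cyclisation; protonation of the 6,7-alkene gives a tertiary cation that is captured by the 2,3-alkene in a six-membered closure, and proton loss gives the ring alkene of the α isomer, the new stereocentre being formed as the racemate.

Step 9
Reactants: 11 (±)-α-cyclogeranic acid
Product: 12 1-phenylethylammonium (S)-2,6,6-trimethylcyclohex-2-ene-1-carboxylate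
Conditions: 1-phenylethylamine (1.0 equiv, the antipode that leads to the (S)-acid), EtOAc, 60 °C to 5 °C; two recrystallisations
Reagents that add atoms: 1-phenylethylamine CC(N)c1ccccc1
Why: Classical resolution by crystallisation of diastereomeric ammonium carboxylates; the stereocentre is selected, not formed, and the hand of the amine is chosen so that the less soluble salt is that of the (S)-acid.

Step 10
Reactants: 12 1-phenylethylammonium (S)-2,6,6-trimethylcyclohex-2-ene-1-carboxylate
Product: 13 (S)-α-cyclogeranic acid [(S)-2,6,6-trimethylcyclohex-2-ene-1-carboxylic acid]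
Conditions: 1 M HCl, Et2O, 0 °C
Reagents that add atoms: none
Why: Acid–base liberation of the carboxylic acid from its salt, under which the α-stereocentre is not enolised.

Step 11
Reactants: 13 (S)-α-cyclogeranic acid
Product: 14 (S)-α-cyclogeraniol {[(S)-2,6,6-trimethylcyclohex-2-en-1-yl]methanol}
Conditions: LiAlH4, THF, 0 °C to reflux
Reagents that add atoms: none
Why: Hydride reduction of the carboxylic acid through its lithium carboxylate, which is not deprotonated at the α-carbon, so the configuration should be kept.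

Step 12
Reactants: 14 (S)-α-cyclogeraniol
Product: 15 phenyl {[(S)-2,6,6-trimethylcyclohex-2-en-1-yl]methyl} sulfide
Conditions: PhSSPh, n-Bu3P, pyridine, rt to 50 °C
Reagents that add atoms: diphenyl disulfide c1ccc(SSc2ccccc2)cc1
Why: Hata reaction; the alcohol is activated as an alkoxyphosphonium ion and displaced by thiophenolate at the primary carbon, a method that works on β-branched primary alcohols of the drimenol type and does not touch the stereocentre.

Step 13
Reactants: 15 phenyl {[(S)-2,6,6-trimethylcyclohex-2-en-1-yl]methyl} sulfide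
Product: 16 (S)-α-cyclogeranyl phenyl sulfone {[(S)-2,6,6-trimethylcyclohex-2-en-1-yl]methyl phenyl sulfone}
Conditions: 30% H2O2, (NH4)6Mo7O24·4H2O (10 mol %), EtOH, 0 °C to rt
Reagents that add atoms: hydrogen peroxide OO
Why: Molybdate-catalysed peroxide oxidation of a sulfide to the sulfone, which is chemoselective for sulfur over the trisubstituted ring alkene.

Step 14
Reactants: 16 (S)-α-cyclogeranyl phenyl sulfone; 9 (S)-2-[(E)-5-bromo-4-methylpent-3-en-1-yl]-2-methyl-6-(triisopropylsilyloxy)-2H-chromene
Product: 18 triisopropyl{[(S)-2-methyl-2-{(E)-4-methyl-6-(phenylsulfonyl)-6-[(S)-2,6,6-trimethylcyclohex-2-en-1-yl]hex-3-en-1-yl}-2H-chromen-6-yl]oxy}silane (epimers at the sulfonyl carbon), via α-lithio sulfone 17 (not isolated)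
Conditions: n-BuLi, THF, −78 °C; then 9, −78 to −20 °C
Reagents that add atoms: none
Why: Alkylation of an α-sulfonyl carbanion with a primary allylic bromide (Julia-type fragment coupling), which proceeds by direct SN2 displacement with retention of the E alkene; the new sulfonyl-bearing centre is uncontrolled and is erased in step 15.

Step 15
Reactants: 18 the coupled sulfone
Product: 19 triisopropyl{[(S)-2-methyl-2-{(E)-4-methyl-6-[(S)-2,6,6-trimethylcyclohex-2-en-1-yl]hex-3-en-1-yl}-2H-chromen-6-yl]oxy}silane
Conditions: 6% Na(Hg), Na2HPO4, THF/MeOH, −20 to 0 °C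
Reagents that add atoms: none
Why: Reductive desulfonylation by electron transfer from sodium amalgam with protonation by buffered methanol, standard for unactivated alkyl phenyl sulfones and mild enough to spare the chromene alkene and the aryl silyl ether.

Step 16
Reactants: 19 the silyl ether of the target
Product: 20 (S)-2-methyl-2-{(E)-4-methyl-6-[(S)-2,6,6-trimethylcyclohex-2-en-1-yl]hex-3-en-1-yl}-2H-chromen-6-ol (CNP0309797.1)
Conditions: n-Bu4NF, AcOH, THF, 0 °C, argon
Reagents that add atoms: none
Why: Fluoride cleavage of the aryl silyl ether, buffered with acetic acid and run under argon so that the oxidation-prone 6-chromenol is not left as its phenoxide.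

**Compound list**

1 | 2,5-dihydroxybenzaldehyde | O=Cc1cc(O)ccc1O | starting material
2 | 2-hydroxy-5-(triisopropylsilyloxy)benzaldehyde | O=Cc1cc(O[Si](C(C)C)(C(C)C)C(C)C)ccc1O | intermediate
3 | 2-ethenyl-4-(triisopropylsilyloxy)phenol | C=Cc1cc(O[Si](C(C)C)(C(C)C)C(C)C)ccc1O | intermediate
4 | geraniol | CC(C)=CCC/C(C)=C/CO | starting material
5 | geranyl methyl carbonate | CC(C)=CCC/C(C)=C/COC(=O)OC | intermediate
6 | triisopropyl{4-{[(S)-3,7-dimethylocta-1,6-dien-3-yl]oxy}-3-ethenylphenoxy}silane | CC(C)=CCC[C@@](C)(C=C)Oc1ccc(O[Si](C(C)C)(C(C)C)C(C)C)cc1C=C | intermediate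
7 | (S)-2-methyl-2-(4-methylpent-3-en-1-yl)-6-(triisopropylsilyloxy)-2H-chromene | CC(C)=CCC[C@@]1(C)C=Cc2cc(O[Si](C(C)C)(C(C)C)C(C)C)ccc2O1 | intermediate
8 | (E)-2-methyl-5-[(S)-2-methyl-6-(triisopropylsilyloxy)-2H-chromen-2-yl]pent-2-en-1-ol | OC/C(C)=C/CC[C@@]1(C)C=Cc2cc(O[Si](C(C)C)(C(C)C)C(C)C)ccc2O1 | intermediate
9 | (S)-2-[(E)-5-bromo-4-methylpent-3-en-1-yl]-2-methyl-6-(triisopropylsilyloxy)-2H-chromene | BrC/C(C)=C/CC[C@@]1(C)C=Cc2cc(O[Si](C(C)C)(C(C)C)C(C)C)ccc2O1 | intermediate
10 | geranic acid | CC(C)=CCC/C(C)=C/C(=O)O | starting material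
11 | (±)-α-cyclogeranic acid | CC1=CCCC(C)(C)C1C(=O)O | intermediate
12 | 1-phenylethylammonium (S)-2,6,6-trimethylcyclohex-2-ene-1-carboxylate (hand of the amine not drawn, here or in step 9) | CC1=CCCC(C)(C)[C@@H]1C(=O)[O-].CC([NH3+])c1ccccc1 | intermediate
13 | (S)-α-cyclogeranic acid | CC1=CCCC(C)(C)[C@@H]1C(=O)O | intermediate
14 | (S)-α-cyclogeraniol | CC1=CCCC(C)(C)[C@@H]1CO | intermediate
15 | phenyl {[(S)-2,6,6-trimethylcyclohex-2-en-1-yl]methyl} sulfide | CC1=CCCC(C)(C)[C@@H]1CSc1ccccc1 | intermediate
16 | (S)-α-cyclogeranyl phenyl sulfone | CC1=CCCC(C)(C)[C@@H]1CS(=O)(=O)c1ccccc1 | intermediate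
17 | α-lithio derivative of sulfone 16 | CC1=CCCC(C)(C)[C@@H]1C([Li])S(=O)(=O)c1ccccc1 | intermediate (not isolated)
18 | triisopropyl{[(S)-2-methyl-2-{(E)-4-methyl-6-(phenylsulfonyl)-6-[(S)-2,6,6-trimethylcyclohex-2-en-1-yl]hex-3-en-1-yl}-2H-chromen-6-yl]oxy}silane | CC1=CCCC(C)(C)[C@@H]1C(C/C(C)=C/CC[C@@]2(C)C=Cc3cc(O[Si](C(C)C)(C(C)C)C(C)C)ccc3O2)S(=O)(=O)c1ccccc1 | intermediate
19 | triisopropyl{[(S)-2-methyl-2-{(E)-4-methyl-6-[(S)-2,6,6-trimethylcyclohex-2-en-1-yl]hex-3-en-1-yl}-2H-chromen-6-yl]oxy}silane | CC1=CCCC(C)(C)[C@@H]1CC/C(C)=C/CC[C@@]1(C)C=Cc2cc(O[Si](C(C)C)(C(C)C)C(C)C)ccc2O1 | intermediate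
20 | (S)-2-methyl-2-{(E)-4-methyl-6-[(S)-2,6,6-trimethylcyclohex-2-en-1-yl]hex-3-en-1-yl}-2H-chromen-6-ol | CC1=CCCC(C)(C)[C@@H]1CC/C(C)=C/CC[C@@]1(C)C=Cc2cc(O)ccc2O1 | target

**Count**

Total steps: 16. Longest linear sequence: 9 steps (steps 1, 2, 4, 5, 6, 7, 14, 15, 16 from 1; equally steps 8 to 16 from 10).

**Steps most likely to fail**

Step 4. The tertiary ether can re-ionise on palladium, which would erode both the branched-to-linear ratio and the enantiomeric purity, and the ortho-vinyl group may slow attack at the hindered terminus. The fallback sets out from 3 and returns at 6, and builds the ether from a propargylic electrophile so that only the branched connectivity can form. Commercial racemic 3,7-dimethyloct-6-en-1-yn-3-ol is converted in the flask (trifluoroacetic anhydride, DBU, MeCN, −5 °C) into 3,7-dimethyloct-6-en-1-yn-3-yl trifluoroacetate F1. With 3 and catalytic CuCl2·2H2O this should give, by copper-catalysed propargylic etherification, racemic triisopropyl{4-[(3,7-dimethyloct-6-en-1-yn-3-yl)oxy]-3-ethenylphenoxy}silane F2. Semihydrogenation (H2, Pd/CaCO3 poisoned with Pb(OAc)2, quinoline, EtOAc, rt) should give racemic triisopropyl{4-[(3,7-dimethylocta-1,6-dien-3-yl)oxy]-3-ethenylphenoxy}silane F3. Its enantiomers would be separated by preparative HPLC on a cellulose carbamate chiral phase to give 6.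

Step 5. The carbene may instead close the carbinol vinyl group onto the trisubstituted alkene (cyclopentene formation with loss of isobutene), or the closure next to the quaternary centre may stall. The fallback sets out from 6 and returns at 8; it removes the competing alkene before the same metathesis and also bypasses step 6.
- mCPBA (1 equiv, NaHCO3, CH2Cl2, 0 °C) should epoxidise only the electron-rich trisubstituted alkene to triisopropyl{4-{[(3S)-5-(3,3-dimethyloxiran-2-yl)-3-methylpent-1-en-3-yl]oxy}-3-ethenylphenoxy}silane F4.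
- H5IO6 (THF/H2O, 0 °C) cleaves the epoxide to (S)-4-[2-ethenyl-4-(triisopropylsilyloxy)phenoxy]-4-methylhex-5-enal F5.
- Wittig reaction with Ph3P=C(CH3)CO2Et (CH2Cl2, rt) gives ethyl (2E,6S)-6-[2-ethenyl-4-(triisopropylsilyloxy)phenoxy]-2,6-dimethylocta-2,7-dienoate F6, whose electron-poor trisubstituted alkene is inert to RuCl2(PCy3)2(=CHPh).
- Ring-closing metathesis under the conditions of step 5 then gives ethyl (E)-2-methyl-5-[(S)-2-methyl-6-(triisopropylsilyloxy)-2H-chromen-2-yl]pent-2-enoate F7.
- i-Bu2AlH (CH2Cl2, −78 °C) reduces the ester to 8.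

Step 14. The carbanion sits next to a ring carbon flanked by a quaternary centre and may alkylate slowly, so that proton transfer and elimination of HBr from the allylic bromide compete. The fallback sets out from 9 and 14 and returns at 19; it exchanges the roles of the partners so that the carbanion is the unhindered allylic one.
- 9 with PhSO2Na (DMF, rt) gives (S)-2-methyl-2-[(E)-4-methyl-5-(phenylsulfonyl)pent-3-en-1-yl]-6-(triisopropylsilyloxy)-2H-chromene F8.
- 14 with I2, PPh3 and imidazole (CH2Cl2, rt) gives (S)-6-(iodomethyl)-1,5,5-trimethylcyclohexene F9.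
- F8 is deprotonated (n-BuLi, THF/HMPA, −78 °C) to the α-lithio allylic sulfone F10, which is alkylated in the same flask with F9 to triisopropyl{[(S)-2-methyl-2-{(E)-4-methyl-5-(phenylsulfonyl)-6-[(S)-2,6,6-trimethylcyclohex-2-en-1-yl]hex-3-en-1-yl}-2H-chromen-6-yl]oxy}silane F11.
- Palladium-catalysed hydride displacement of the allylic sulfonyl group (PdCl2(dppp), LiEt3BH, THF, 0 °C) then gives 19.

**Further compounds**

F1 | step 4 | 3,7-dimethyloct-6-en-1-yn-3-yl trifluoroacetate (racemic) | CC(C)=CCCC(C)(C#C)OC(=O)C(F)(F)F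
F2 | step 4 | triisopropyl{4-[(3,7-dimethyloct-6-en-1-yn-3-yl)oxy]-3-ethenylphenoxy}silane (racemic) | CC(C)=CCCC(C)(C#C)Oc1ccc(O[Si](C(C)C)(C(C)C)C(C)C)cc1C=C
F3 | step 4 | triisopropyl{4-[(3,7-dimethylocta-1,6-dien-3-yl)oxy]-3-ethenylphenoxy}silane (racemic) | CC(C)=CCCC(C)(C=C)Oc1ccc(O[Si](C(C)C)(C(C)C)C(C)C)cc1C=C
F4 | step 5 | triisopropyl{4-{[(3S)-5-(3,3-dimethyloxiran-2-yl)-3-methylpent-1-en-3-yl]oxy}-3-ethenylphenoxy}silane (epimers at the oxirane carbon) | CC1(C)OC1CC[C@@](C)(C=C)Oc1ccc(O[Si](C(C)C)(C(C)C)C(C)C)cc1C=C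
F5 | step 5 | (S)-4-[2-ethenyl-4-(triisopropylsilyloxy)phenoxy]-4-methylhex-5-enal | O=CCC[C@@](C)(C=C)Oc1ccc(O[Si](C(C)C)(C(C)C)C(C)C)cc1C=C
F6 | step 5 | ethyl (2E,6S)-6-[2-ethenyl-4-(triisopropylsilyloxy)phenoxy]-2,6-dimethylocta-2,7-dienoate | CCOC(=O)/C(C)=C/CC[C@@](C)(C=C)Oc1ccc(O[Si](C(C)C)(C(C)C)C(C)C)cc1C=C
F7 | step 5 | ethyl (E)-2-methyl-5-[(S)-2-methyl-6-(triisopropylsilyloxy)-2H-chromen-2-yl]pent-2-enoate | CCOC(=O)/C(C)=C/CC[C@@]1(C)C=Cc2cc(O[Si](C(C)C)(C(C)C)C(C)C)ccc2O1
F8 | step 14 | (S)-2-methyl-2-[(E)-4-methyl-5-(phenylsulfonyl)pent-3-en-1-yl]-6-(triisopropylsilyloxy)-2H-chromene | O=S(=O)(C/C(C)=C/CC[C@@]1(C)C=Cc2cc(O[Si](C(C)C)(C(C)C)C(C)C)ccc2O1)c1ccccc1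
F9 | step 14 | (S)-6-(iodomethyl)-1,5,5-trimethylcyclohexene | CC1=CCCC(C)(C)[C@@H]1CI
F10 | step 14 | α-lithio derivative of allylic sulfone F8 | [Li]C(/C(C)=C/CC[C@@]1(C)C=Cc2cc(O[Si](C(C)C)(C(C)C)C(C)C)ccc2O1)S(=O)(=O)c1ccccc1
F11 | step 14 | triisopropyl{[(S)-2-methyl-2-{(E)-4-methyl-5-(phenylsulfonyl)-6-[(S)-2,6,6-trimethylcyclohex-2-en-1-yl]hex-3-en-1-yl}-2H-chromen-6-yl]oxy}silane (epimers at the sulfonyl carbon) | CC1=CCCC(C)(C)[C@@H]1CC(/C(C)=C/CC[C@@]2(C)C=Cc3cc(O[Si](C(C)C)(C(C)C)C(C)C)ccc3O2)S(=O)(=O)c1ccccc1
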